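**Plan**
1. Late disconnections: the ring C hydroxyquinone comes from an 11,14-dimethoxy-12-silyloxy arene, and the C6=C7 enol-lactone double bond from a C7 ketone (reduction, dehydration).
2. Central disconnection: the C4–C5 bond and the lactone O–C6 bond are cut together. Ring B is raised to the tropone level, so that C5 and C6 are the β- and α-carbons of a C7 carbonyl with bromine on C6. C19 is tied to O1 as a δ-lactone whose enolate carbon is C4.
3. Enabling feature: the C1 hydroxyl and the C19 carboxyl are cis across ring A (C1/C4), and C5–C6 of ring B adjoin C7 on ring C. One lactone enolate can therefore add to C5 and pass its carboxyl oxygen to C6.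
4. Forward order: ring C aldehyde, crossed aldol condensation, Friedel–Crafts closure of ring B (C7–C8), side chain by asymmetric dialkylzinc addition and lactonisation, bromotropone, ring A and γ-lactone in one operation, C7 deoxygenation, quinone.
5. Stereochemistry: C1 (R) by catalyst control; C4 relayed from C1 through the lactone tether; C5 from the chelated Michael transition state; the C6 and C7 stereocentres are transient.

Key step: step 11

Remark: locants follow icetexane numbering (ring A = C1–C5, C10; ring B = C5–C10 and C20; ring C = C8, C9, C11–C14; C19 = lactone carbonyl). Compound 7 is assumed to be purchasable.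
Remark: 12–17 are carried as epimer mixtures at the methyl-bearing carbon (C4), and 19–21 as mixtures at C6 and C7; all of these centres are set or erased later.

**Step 1**
Reactants: 1 1,2,4-trimethoxybenzene
Product: 2 2-(2,3,6-trimethoxyphenyl)propan-2-ol
Conditions: n-BuLi, THF, 0 °C; acetone, −78 °C → rt
Reagents that add atoms: acetone, CC(C)=O
Why: Directed ortho-metalation removes the proton flanked by two methoxy groups, and the aryllithium adds to acetone (1,2-addition).

**Step 2**
Reactants: 2 2-(2,3,6-trimethoxyphenyl)propan-2-ol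
Product: 3 2-isopropyl-1,3,4-trimethoxybenzene
Conditions: Et3SiH, CF3CO2H, CH2Cl2, 0 °C → rt
Reagents that add atoms: none
Why: Ionic hydrogenation should work because the tertiary benzylic cation, stabilised by the electron-rich ring, is reduced by hydride transfer from the silane.

**Step 3**
Reactants: 3 2-isopropyl-1,3,4-trimethoxybenzene
Product: 4 2-isopropyl-3,6-dimethoxyphenol
Conditions: BCl3, CH2Cl2, −20 → 0 °C
Reagents that add atoms: none
Why: Lewis-acid ether cleavage should select the methoxy group flanked on both sides (OMe and isopropyl), which is twisted out of the ring plane and can chelate boron with its neighbour, as in the central demethylation of 1,2,3-trimethoxyarenes.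

**Step 4**
Reactants: 4 2-isopropyl-3,6-dimethoxyphenol
Product: 5 tert-butyl(2-isopropyl-3,6-dimethoxyphenoxy)dimethylsilane
Conditions: TBSCl, imidazole, DMF, 40 °C
Reagents that add atoms: tert-butyldimethylsilyl chloride, CC(C)(C)[Si](C)(C)Cl
Why: Standard O-silylation masks the future C12 oxygen with a group that fluoride or aqueous acid removes at the quinone stage.

**Step 5**
Reactants: 5 tert-butyl(2-isopropyl-3,6-dimethoxyphenoxy)dimethylsilane
Product: 6 3-(tert-butyldimethylsilyloxy)-4-isopropyl-2,5-dimethoxybenzaldehyde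
Conditions: s-BuLi, TMEDA, THF, −78 °C; DMF
Reagents that add atoms: N,N-dimethylformamide, CN(C)C=O
Why: Directed ortho-metalation and formylation should occur at the ring hydrogen next to the C11 methoxy group (future C9), which is ortho to one oxygen and meta to two more and so is more acidic than the other ring hydrogen.

**Step 6**
Reactants: 6 3-(tert-butyldimethylsilyloxy)-4-isopropyl-2,5-dimethoxybenzaldehyde; 7 tert-butyl 5-oxopentanoate
Product: 8 tert-butyl (E)-4-formyl-5-[3-(tert-butyldimethylsilyloxy)-4-isopropyl-2,5-dimethoxyphenyl]pent-4-enoate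
Conditions: pyrrolidine (cat.), PhCO2H (cat.), toluene, 50 °C, slow addition of 7
Reagents that add atoms: none
Why: Amine-catalysed crossed aldol condensation (enamine of the enolisable aldehyde onto the non-enolisable aryl aldehyde, then elimination) should give the thermodynamic (E)-enal with the aryl group cis to the ester chain.

**Step 7**
Reactants: 8 tert-butyl (E)-4-formyl-5-arylpent-4-enoate
Product: 10 3-(tert-butyldimethylsilyloxy)-2-isopropyl-1,4-dimethoxy-9-oxo-8,9-dihydro-7H-benzo[7]annulene-6-carbaldehyde (ring B keto enal: C7 ketone, C10=C20, formyl carbon = C1), via carboxylic acid 9 (not isolated)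
Conditions: CF3CO2H, CH2Cl2, 0 °C; then (CF3CO)2O, 0 °C → rt
Reagents that add atoms: none
Why: After tert-butyl ester cleavage, intramolecular Friedel–Crafts acylation through the mixed anhydride should close the seven-membered ring B at C8 (ortho to OMe, para to the silyloxy group), since the E-alkene holds the acyl chain next to the ring.

**Step 8**
Reactants: 11 3-methyloxolan-2-one (α-methyl-γ-butyrolactone, racemic)
Product: 12 ethyl 4-iodo-2-methylbutanoate
Conditions: NaI, Me3SiCl, MeCN, 60 °C; then EtOH, rt
Reagents that add atoms: sodium iodide, [Na+].[I-]; ethanol, CCO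
Why: Iodotrimethylsilane formed in the flask opens the lactone by SN2 attack of iodide at the O–CH2 carbon, and the resulting acid is esterified by ethanol under the acidic conditions.

**Step 9**
Reactants: 10 ring B keto enal; 12 ethyl 4-iodo-2-methylbutanoate
Product: 15 (6R)-6-[3-(tert-butyldimethylsilyloxy)-2-isopropyl-1,4-dimethoxy-9-oxo-8,9-dihydro-7H-benzo[7]annulen-6-yl]-3-methyloxan-2-one, via dialkylzinc 13 (not isolated), via hydroxy ester 14 (not isolated)
Conditions: 12, Et2Zn, CuI (cat.), 50 °C, then vacuum; 10, Ti(OiPr)4, (1S,2S)-1,2-bis(trifluoromethanesulfonamido)cyclohexane (8 mol %), toluene, −20 → 40 °C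
Reagents that add atoms: none
Why: Iodine–zinc exchange gives the ester-bearing dialkylzinc, whose titanium/bis-sulfonamide-catalysed addition is selective for the aldehyde over the aryl ketone and sets C1 as (R) by catalyst control, and the δ-alkoxide then closes onto the ethyl ester (titanium-mediated transesterification) to the δ-lactone.

**Step 10**
Reactants: 15 δ-lactone ketone
Product: 17 (6R)-6-[8-bromo-3-(tert-butyldimethylsilyloxy)-2-isopropyl-1,4-dimethoxy-9-oxo-9H-benzo[7]annulen-6-yl]-3-methyloxan-2-one (6-bromobenzotropone), via gem-dibromide 16 (not isolated)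
Conditions: LiN(SiMe3)2 then NBS, THF, −78 °C (two cycles); then DBU, 0 °C
Reagents that add atoms: N-bromosuccinimide, O=C1CCC(=O)N1Br
Why: Two enolate brominations at C6, the only enolisable position of the aryl ketone, followed by E2 loss of HBr across C5–C6 should give the fully conjugated 2-bromotropone (bromination–dehydrobromination route to tropones).

**Step 11**
Reactants: 17 6-bromobenzotropone δ-lactone
Product: 19 (1R,4S,5R)-1-hydroxy-7-oxo-19,6-olide with C10=C20 and the silylated ring C (keto γ-lactone alcohol), via bridged bromo ketone 18 (not isolated)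
Conditions: LiN(SiMe3)2, THF, −78 → −30 °C; AcOH, −78 °C; then AgOSO2CF3, 2,6-lutidine, acetone/H2O, 0 °C → rt
Reagents that add atoms: water, O
Why: Proposed new method: LiN(SiMe3)2 forms the δ-lactone enolate (C4), which adds to C5, the β-carbon of the C7(=O)–C6(Br)=C5 unit of the benzotropone, giving the 2-oxabicyclo[2.2.2]octanone 18 after protonation at C6; silver-assisted loss of bromide from C6 with participation of the lactone carbonyl oxygen then gives a dioxacarbenium ion that water opens at C19, freeing O1 as the alcohol and leaving the strain-free 19,6-γ-lactone. The closest known reaction types are Michael-initiated ring closure of ester enolates onto α-bromo enones, intramolecular enolate Michael additions that build bicyclo[2.2.2]octanes, and silver-promoted displacement of α-bromo ketones by carboxyl oxygen with translactonisation. Ring A closes 6-exo-trig in the conjugate addition and the γ-lactone 5-exo-tet in the displacement. C4 is fixed by the tether, because C19 and O1 can only be bridged cis across ring A, and C5 by a lithium-chelated transition state in which the enolate oxygen lies over the C7 carbonyl so that C6 ends syn to the lactone bridge; C6 is epimerisable and is erased later. The step needs attack at C5 and not at the vinylogous position C20, which the polarisation of the bromo enone and the chelate geometry should secure, and substitution at C6 in preference to loss of HBr with return to a tropone, which the intramolecular oxygen nucleophile and the non-basic silver conditions should secure.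

**Step 12**
Reactants: 19 keto γ-lactone alcohol
Product: 20 (1R,4S,5R)-1-(tert-butyldimethylsilyloxy)-7-oxo-19,6-olide
Conditions: TBSCl, imidazole, DMF, rt
Reagents that add atoms: tert-butyldimethylsilyl chloride, CC(C)(C)[Si](C)(C)Cl
Why: Silylation of the only free hydroxyl ensures that only the C7 alcohol is dehydrated later.

**Step 13**
Reactants: 20 C1 silyl ether ketone
Product: 21 (1R,4S,5R)-1-(tert-butyldimethylsilyloxy)-7-hydroxy-19,6-olide
Conditions: NaBH4, MeOH/THF, −20 °C
Reagents that add atoms: none
Why: Hydride reduction should be chemoselective for the aryl ketone over the hindered lactone, and the C7 configuration is irrelevant.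

**Step 14**
Reactants: 21 C7 alcohol
Product: 22 (1R,4S,5R)-1-(tert-butyldimethylsilyloxy)-6,7-didehydro-19,6-olide (enol lactone, ring B cycloheptatriene)
Conditions: methyl N-(triethylammoniosulfonyl)carbamate, toluene, 50 °C
Reagents that add atoms: none
Why: Dehydration of the benzylic alcohol with the sulfamoyl carbamate inner salt (syn-elimination or ion pair) can only take the C6 hydrogen, which gives the arene-conjugated enol lactone.

**Step 15**
Reactants: 22 enol lactone
Product: 24 1-O-(tert-butyldimethylsilyl) derivative of the target, via silyloxyquinone 23 (not isolated)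
Conditions: (NH4)2Ce(NO3)6, MeCN/H2O, 0 °C
Reagents that add atoms: water, O
Why: Oxidative demethylation of the para-dimethoxyarene should give the 11,14-quinone, and the vinylogous silyl ester at O12 is hydrolysed in the aqueous acidic medium.

**Step 16**
Reactants: 24 1-O-silyl quinone
Product: 25 target
Conditions: HF·pyridine, THF, 0 °C → rt
Reagents that add atoms: none
Why: Fluoride cleaves the secondary silyl ether under mildly acidic conditions that the enol lactone and the hydroxyquinone should tolerate.

**Compound list**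
1 | 1,2,4-trimethoxybenzene | COc1ccc(OC)c(OC)c1 | starting material
2 | 2-(2,3,6-trimethoxyphenyl)propan-2-ol | COc1ccc(OC)c(OC)c1C(C)(C)O | intermediate
3 | 2-isopropyl-1,3,4-trimethoxybenzene | COc1ccc(OC)c(OC)c1C(C)C | intermediate
4 | 2-isopropyl-3,6-dimethoxyphenol | COc1ccc(OC)c(O)c1C(C)C | intermediate
5 | tert-butyl(2-isopropyl-3,6-dimethoxyphenoxy)dimethylsilane | COc1ccc(OC)c(O[Si](C)(C)C(C)(C)C)c1C(C)C | intermediate
6 | 3-(tert-butyldimethylsilyloxy)-4-isopropyl-2,5-dimethoxybenzaldehyde | COc1cc(C=O)c(OC)c(O[Si](C)(C)C(C)(C)C)c1C(C)C | intermediate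
7 | tert-butyl 5-oxopentanoate | CC(C)(C)OC(=O)CCCC=O | starting material
8 | tert-butyl (E)-4-formyl-5-[3-(tert-butyldimethylsilyloxy)-4-isopropyl-2,5-dimethoxyphenyl]pent-4-enoate | O=C/C(CCC(=O)OC(C)(C)C)=C/c1cc(OC)c(C(C)C)c(O[Si](C)(C)C(C)(C)C)c1OC | intermediate
9 | (E)-4-formyl-5-arylpent-4-enoic acid (free acid of 8) | O=C/C(CCC(=O)O)=C/c1cc(OC)c(C(C)C)c(O[Si](C)(C)C(C)(C)C)c1OC | intermediate
10 | 3-(tert-butyldimethylsilyloxy)-2-isopropyl-1,4-dimethoxy-9-oxo-8,9-dihydro-7H-benzo[7]annulene-6-carbaldehyde | O=CC1=Cc2c(OC)c(O[Si](C)(C)C(C)(C)C)c(C(C)C)c(OC)c2C(=O)CC1 | intermediate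
11 | 3-methyloxolan-2-one (racemic) | CC1CCOC1=O | starting material
12 | ethyl 4-iodo-2-methylbutanoate (racemic) | CCOC(=O)C(C)CCI | intermediate
13 | bis(4-ethoxy-3-methyl-4-oxobutyl)zinc | CCOC(=O)C(C)CC[Zn]CCC(C)C(=O)OCC | intermediate
14 | ethyl (5R)-5-hydroxy-2-methyl-5-(ring B keto-alkenyl)pentanoate, C2 epimers | CCOC(=O)C(C)CC[C@@H](O)C1=Cc2c(OC)c(O[Si](C)(C)C(C)(C)C)c(C(C)C)c(OC)c2C(=O)CC1 | intermediate
15 | (6R)-6-[3-(tert-butyldimethylsilyloxy)-2-isopropyl-1,4-dimethoxy-9-oxo-8,9-dihydro-7H-benzo[7]annulen-6-yl]-3-methyloxan-2-one, C3 epimers | CC1CC[C@@H](OC1=O)C1=Cc2c(OC)c(O[Si](C)(C)C(C)(C)C)c(C(C)C)c(OC)c2C(=O)CC1 | intermediate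
16 | 8,8-dibromo derivative of 15 (C6 gem-dibromide) | CC1CC[C@@H](OC1=O)C1=Cc2c(OC)c(O[Si](C)(C)C(C)(C)C)c(C(C)C)c(OC)c2C(=O)C(Br)(Br)C1 | intermediate
17 | (6R)-6-[8-bromo-3-(tert-butyldimethylsilyloxy)-2-isopropyl-1,4-dimethoxy-9-oxo-9H-benzo[7]annulen-6-yl]-3-methyloxan-2-one | CC1CC[C@@H](OC1=O)C1=Cc2c(OC)c(O[Si](C)(C)C(C)(C)C)c(C(C)C)c(OC)c2C(=O)C(Br)=C1 | intermediate
18 | (1R,4S,5R)-6-bromo-7-oxo-1,19-olide (2-oxabicyclo[2.2.2]octan-3-one bridging C1 and C4 of ring A, C10=C20), C6 epimers | C[C@@]12CC[C@@H](OC1=O)C1=Cc3c(OC)c(O[Si](C)(C)C(C)(C)C)c(C(C)C)c(OC)c3C(=O)C(Br)[C@@H]21 | intermediate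
19 | (1R,4S,5R)-1-hydroxy-7-oxo-19,6-olide, ring C as 11,14-dimethoxy-12-silyloxy arene, C6 epimers | C[C@@]12CC[C@@H](O)C3=Cc4c(OC)c(O[Si](C)(C)C(C)(C)C)c(C(C)C)c(OC)c4C(=O)C(OC1=O)[C@H]32 | intermediate
20 | (1R,4S,5R)-1-(tert-butyldimethylsilyloxy)-7-oxo-19,6-olide | C[C@@]12CC[C@@H](O[Si](C)(C)C(C)(C)C)C3=Cc4c(OC)c(O[Si](C)(C)C(C)(C)C)c(C(C)C)c(OC)c4C(=O)C(OC1=O)[C@H]32 | intermediate
21 | (1R,4S,5R)-1-(tert-butyldimethylsilyloxy)-7-hydroxy-19,6-olide, C6/C7 epimers | C[C@@]12CC[C@@H](O[Si](C)(C)C(C)(C)C)C3=Cc4c(OC)c(O[Si](C)(C)C(C)(C)C)c(C(C)C)c(OC)c4C(O)C(OC1=O)[C@H]32 | intermediate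
22 | (1R,4S,5R)-1-(tert-butyldimethylsilyloxy)-6,7-didehydro-19,6-olide with protected ring C | C[C@@]12CC[C@@H](O[Si](C)(C)C(C)(C)C)C3=Cc4c(OC)c(O[Si](C)(C)C(C)(C)C)c(C(C)C)c(OC)c4C=C(OC1=O)[C@H]32 | intermediate
23 | 1,12-bis-O-(tert-butyldimethylsilyl) derivative of the target | C[C@@]12CC[C@@H](O[Si](C)(C)C(C)(C)C)C3=CC4=C(C=C(OC1=O)[C@H]32)C(=O)C(C(C)C)=C(O[Si](C)(C)C(C)(C)C)C4=O | intermediate
24 | 1-O-(tert-butyldimethylsilyl) derivative of the target | C[C@@]12CC[C@@H](O[Si](C)(C)C(C)(C)C)C3=CC4=C(C=C(OC1=O)[C@H]32)C(=O)C(C(C)C)=C(O)C4=O | intermediate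
25 | target | CC(C)C1=C(O)C(=O)C2=C(C=C3OC(=O)[C@@]4(C)CC[C@@H](O)C(=C2)[C@@H]34)C1=O | target

Total steps: 16. Longest linear sequence: 15 (steps 1–7 and 9–16).

**Steps most likely to fail**

Step 11. The bromo ketone adduct may lose HBr and rearomatise to a tropone before the carboxyl oxygen arrives, or the enolate may add at the vinylogous terminus C20. The fallback builds the two bonds one after the other with known reactions, setting out from 15 and returning at 19. IBX in DMSO at 70 °C dehydrogenates C5–C6 of 15 to the bromine-free benzotropone lactone F1. LiN(SiMe3)2 in THF then effects the intramolecular Michael addition to give the bridged lactone ketone F2. KN(SiMe3)2 followed by 2-(phenylsulfonyl)-3-phenyloxaziridine hydroxylates the ketone enolate at C6 to the α-hydroxy ketone F3. Camphorsulfonic acid in toluene moves the acyl group from O1 to the C6 hydroxyl (translactonisation driven by release of the bicyclic strain) to give 19.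

Step 15. Over-oxidation may compete with quinone formation: electron and hydride loss from the arene-conjugated cycloheptatriene would lead toward a benzotropylium species. The fallback oxidises ring C before the C6=C7 bond exists, setting out from 21 and returning at 24. (NH4)2Ce(NO3)6 on the saturated alcohol 21 gives the hydroxyquinone alcohol F4. Na2S2O4 reduces it to the hydroquinone F5. Pyridinium p-toluenesulfonate then dehydrates F5 through an ortho-quinone methide at C7, and air reoxidises the product to 24.

Step 5. Metalation may occur at the wrong ring position (next to the C14 methoxy group). The fallback blocks that position, setting out from 5 and returning at 6. NBS in MeCN at 0 °C brominates the position para to the silyloxy group to give the aryl bromide F6. LiN(iPr)2 in THF at −78 °C followed by DMF formylates the single remaining ring hydrogen, flanked by Br and OMe, to give the bromo aldehyde F7. Pd(OAc)2/PPh3 with HCO2H/Et3N removes the bromine to give 6.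

**Further compounds**
F1 | step 11 | (6R)-6-[3-(tert-butyldimethylsilyloxy)-2-isopropyl-1,4-dimethoxy-9-oxo-9H-benzo[7]annulen-6-yl]-3-methyloxan-2-one (bromine-free benzotropone) | CC1CC[C@@H](OC1=O)C1=Cc2c(OC)c(O[Si](C)(C)C(C)(C)C)c(C(C)C)c(OC)c2C(=O)C=C1
F2 | step 11 | bridged 1,19-olide 7-ketone with C6 methylene (Michael adduct, same C1/C4/C5 arrangement as 18) | C[C@@]12CC[C@@H](OC1=O)C1=Cc3c(OC)c(O[Si](C)(C)C(C)(C)C)c(C(C)C)c(OC)c3C(=O)C[C@@H]21
F3 | step 11 | bridged 1,19-olide 6-hydroxy-7-ketone | C[C@@]12CC[C@@H](OC1=O)C1=Cc3c(OC)c(O[Si](C)(C)C(C)(C)C)c(C(C)C)c(OC)c3C(=O)C(O)[C@@H]21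
F4 | step 15 | 1-O-(tert-butyldimethylsilyl)-7-hydroxy-6,7-dihydro quinone (12-hydroxy-11,14-quinone, 19,6-olide) | C[C@@]12CC[C@@H](O[Si](C)(C)C(C)(C)C)C3=CC4=C(C(O)C(OC1=O)[C@H]32)C(=O)C(C(C)C)=C(O)C4=O
F5 | step 15 | hydroquinone of F4 (11,12,14-trihydroxy arene) | C[C@@]12CC[C@@H](O[Si](C)(C)C(C)(C)C)C3=Cc4c(O)c(O)c(C(C)C)c(O)c4C(O)C(OC1=O)[C@H]32
F6 | step 5 | (4-bromo-2-isopropyl-3,6-dimethoxyphenoxy)(tert-butyl)dimethylsilane | COc1c(Br)cc(OC)c(O[Si](C)(C)C(C)(C)C)c1C(C)C
F7 | step 5 | 6-bromo-3-(tert-butyldimethylsilyloxy)-4-isopropyl-2,5-dimethoxybenzaldehyde | COc1c(Br)c(C=O)c(OC)c(O[Si](C)(C)C(C)(C)C)c1C(C)C
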